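All runs are simulated for substances that don't exist.

A ratio of two rates was what I wanted from this flask: how fast target is lost against how fast it is fed.

| setting | dawn | noon | flask |
|---|---|---|---|
| solid substrate | 13 mM | 30 mM | 20 mM |
| gas | 3.9 mM (held) | 3.9 mM (held) | 3.9 mM (held) |
| remark | run made earlier | run made earlier |  |
| time |  |  | 2.0 h |

- dawn (time / min: target / %, solid substrate / %): 2.00: 30.3, 53.6; 5.00: 90.5, 0; 10.0: 90.6, 0; 25.0: 75.7, 0.9; 50.0: 58.7, 1.5; 120: 36.4, 1.1
- noon (time / min: target / %, solid substrate / %): 2.00: 11.3, 80.0; 5.00: 40.1, 51.0; 10.0: 83.0, 7.6; 25.0: 78.7, 1.1; 50.0: 60.9, 0; 120: 35.4, 0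

(standard deviation of a reading: 1 percentage point)

- solid substrate is a solid; its amount is given per volume of the solution
- at the start none of reagent is dissolved
- the analysis behind the earlier runs scatters by 1 percentage point, standard deviation
- what may be going on: solid substrate <-> dissolved substrate; dissolved substrate + reagent -> target; target <-> isomer of the product; gas <-> reagent
- at the start none of the solid substrate is in solution

- when, up to 2.0 h, the flask holds most target
- the amount of target, in percent of the solid substrate charged, at that time

1. I read the feed from the noon run: between 2.00 min and 5.00 min, solid substrate disappeared at 2.90 mM min⁻¹, and I took that rate for this flask.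

2. I read the loss from the dawn run, with solid substrate reading 0 %: from 10.0 min to 25.0 min, [target] fell by a fraction 0.0120 min⁻¹.

3. The loss ratio, the loss rate at a [target] equal to the whole charge divided by the feed rate, came to 0.0826. Time dropped out.

4. I turned the question round. The opposite outcome, target lost as fast as it is fed, needs this ratio near one, and this flask stood far below that.

5. With solid substrate as limiting reagent, the feed lasted about 6.90 min. Meanwhile [target] averaged half the charge, so I expected a peak near 95.9 %.

The forecast said 90.5 % at 0.16 h, lower than my figure: “This looks zero-order, probably limited by reagent supply from the held gas”.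

The flask gave 94.1 % at 0.142 h, so the forecast held and my figure stood 1.8 percentage points too high.

    solid substrate ⇌ dissolved substrate, rate k1*(cs1 - [dissolved substrate]) while solid is left; crystals form when [dissolved substrate] > cs1 (solubility = 11.0 mM, k = 0.00500 s⁻¹)
    dissolved substrate + reagent → target (k = 18.0 M⁻¹ s⁻¹)
    target ⇌ isomer of the product (K = 2.50, k = 2.20 × 10⁻⁴ s⁻¹)
    gas ⇌ reagent, rate k4*(csat - [reagent]) (kL = 0.0190 s⁻¹)

Without the path from target to isomer of the product, the highest target rose from 94.1 % to 100 %. In a neighbour flask with 50 mM of solid substrate, the loss ratio is 0.207, which points to a peak near 89.6 %. The computed neighbour flask reached 88.4 %.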